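**Strategy.** Ring B is a cyclohexene whose C8=C9 double bond marks it as a Diels–Alder adduct. An intramolecular [4+2] between the C7=C8–C9=C10 diene and a C5=C6 dienophile, tethered by C1–C4, forms the C6–C7 and C5–C10 bonds, both rings and the C5, C6 and C10 stereocentres at once. The target's syn-diaxial C19–OH/C6β–O pair is exploited: O19 is tied to C6 through boron in a six-membered alkenylboronic half ester, which locks the dienophile cis, activates it and steers the diene to one face from the single C4 stereocentre. The precursor is an acyclic 3-oxo triene; C–B oxidation, C3 reduction and acylation finish the route.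

Key step: step 11

Remark: atoms are numbered as in the labdane skeleton (target = 3R,4S,5R,6R,10S,13E); the absolute sense of the iridium-catalysed coupling in step 6 is selected through the ligand enantiomer.

Step 1
Reactants: 1 but-2-yn-1-ol; 2 prop-1-en-2-ylmagnesium bromide; 3 allyl bromide
Product: 5 (2Z)-3-methyl-2-(prop-1-en-2-yl)hexa-2,5-dien-1-ol, via alkenylmagnesium chelate 4 (not isolated)
Conditions: 2 (3.5 equiv), CuI (10 mol%), THF–toluene, 0 to 70 °C; then 3, 0 °C to rt; aq NH4Cl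
Reagents that add atoms: none
Why: Hydroxyl-directed anti-carbomagnesiation puts the isopropenyl group on the alkyne carbon next to CH2OH and magnesium, held cis to CH2O in a five-membered chelate, on the methyl-bearing carbon, so copper-mediated allylation with retention should place allyl cis to CH2OH and isopropenyl cis to methyl.

Step 2
Reactants: 5 (2Z)-3-methyl-2-(prop-1-en-2-yl)hexa-2,5-dien-1-ol
Product: 6 (3Z)-3-(bromomethyl)-2,4-dimethylhepta-1,3,6-triene
Conditions: CBr4, PPh3, CH2Cl2, 0 °C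
Reagents that add atoms: carbon tetrabromide, BrC(Br)(Br)Br
Why: Appel bromination of the primary allylic alcohol is neutral and proceeds by SN2 at the primary carbon, so the tetrasubstituted alkene geometry should be untouched.

Step 3
Reactants: 6 (3Z)-3-(bromomethyl)-2,4-dimethylhepta-1,3,6-triene; 7 tert-butyl 3-oxobutanoate
Product: 9 tert-butyl (2Z,6E)-3-[(diethoxyphosphoryl)oxy]-7-methyl-6-(prop-1-en-2-yl)deca-2,6,9-trienoate, via sodium keto ester enolate 8 (not isolated)
Conditions: 7, NaH, then n-BuLi, THF, 0 °C; 6, 0 °C; then ClP(O)(OEt)2, 0 °C to rt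
Reagents that add atoms: diethyl chlorophosphate, CCOP(=O)(Cl)OCC
Why: γ-Alkylation of the acetoacetate dianion by the allylic bromide leaves the chelated (Z)-enolate, which O-phosphorylation should trap as the (Z)-enol phosphate.

Step 4
Reactants: 9 tert-butyl (2Z,6E)-3-[(diethoxyphosphoryl)oxy]-7-methyl-6-(prop-1-en-2-yl)deca-2,6,9-trienoate
Product: 10 tert-butyl (2E,6E)-3,7-dimethyl-6-(prop-1-en-2-yl)deca-2,6,9-trienoate
Conditions: Me2CuLi (from MeLi and CuI), Et2O, −78 to −45 °C
Reagents that add atoms: lithium dimethylcuprate, [Li+].C[Cu-]C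
Why: Cuprate addition–elimination on the enol phosphate replaces phosphate by methyl with retention, which should fix the 13E trisubstituted enoate.

Step 5
Reactants: 10 tert-butyl (2E,6E)-3,7-dimethyl-6-(prop-1-en-2-yl)deca-2,6,9-trienoate
Product: 12 tert-butyl (2E,6E)-10-hydroxy-3,7-dimethyl-6-(prop-1-en-2-yl)deca-2,6-dienoate, via alkyl-9-BBN adduct 11 (not isolated)
Conditions: 9-BBN (1.1 equiv), THF, 0 °C to rt; then NaOH, H2O2, 0 °C
Reagents that add atoms: hydrogen peroxide, OO
Why: 9-BBN should hydroborate only the monosubstituted terminal alkene (anti-Markovnikov), the 1,1-disubstituted diene terminus and the more substituted alkenes being far slower, and oxidation gives the primary alcohol.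

Step 6
Reactants: 12 tert-butyl (2E,6E)-10-hydroxy-3,7-dimethyl-6-(prop-1-en-2-yl)deca-2,6-dienoate; 13 2-methyl-2-vinyloxirane (racemic)
Product: 14 tert-butyl (2E,6E,10S,11S)-10-hydroxy-11-(hydroxymethyl)-3,7,11-trimethyl-6-(prop-1-en-2-yl)trideca-2,6,12-trienoate
Conditions: π-allyliridium C,O-benzoate catalyst from [Ir(cod)Cl]2, Tol-BINAP (enantiomer chosen for 11S), 4-cyano-3-nitrobenzoic acid and allyl acetate (5 mol%), K3PO4 (5 mol%), THF, 60 °C
Reagents that add atoms: none
Why: In this iridium-catalysed transfer-hydrogenative tert-(hydroxy)prenylation the alcohol is dehydrogenated to the aldehyde, which the σ-allyliridium from the vinyl epoxide attacks through a closed chair transition state, the chiral catalyst setting the quaternary C4 (anti to the C3 hydroxyl, whose configuration is erased in step 8).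

Step 7
Reactants: 14 tert-butyl (2E,6E,10S,11S)-10-hydroxy-11-(hydroxymethyl)-3,7,11-trimethyl-6-(prop-1-en-2-yl)trideca-2,6,12-trienoate
Product: 15 tert-butyl (2E,6E,10S,11S)-10-hydroxy-3,7,11-trimethyl-6-(prop-1-en-2-yl)-11-{[(triethylsilyl)oxy]methyl}trideca-2,6,12-trienoate
Conditions: TESCl (1.05 equiv), imidazole, CH2Cl2, −40 °C
Reagents that add atoms: chlorotriethylsilane, CC[Si](Cl)(CC)CC
Why: The primary hydroxyl should be silylated much faster than the secondary hydroxyl flanked by the quaternary carbon.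

Step 8
Reactants: 15 tert-butyl (2E,6E,10S,11S)-10-hydroxy-3,7,11-trimethyl-6-(prop-1-en-2-yl)-11-{[(triethylsilyl)oxy]methyl}trideca-2,6,12-trienoate
Product: 16 tert-butyl (2E,6E,11S)-3,7,11-trimethyl-10-oxo-6-(prop-1-en-2-yl)-11-{[(triethylsilyl)oxy]methyl}trideca-2,6,12-trienoate
Conditions: Dess–Martin periodinane, NaHCO3, CH2Cl2, rt
Reagents that add atoms: none
Why: Dess–Martin oxidation of the only free alcohol gives the C3 ketone and removes the C3 configuration, which step 6 delivers with the wrong sense for the target.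

Step 9
Reactants: 16 tert-butyl (2E,6E,11S)-3,7,11-trimethyl-10-oxo-6-(prop-1-en-2-yl)-11-{[(triethylsilyl)oxy]methyl}trideca-2,6,12-trienoate
Product: 17 tert-butyl (2E,6E,11S)-11-(hydroxymethyl)-3,7,11-trimethyl-10-oxo-6-(prop-1-en-2-yl)trideca-2,6,12-trienoate
Conditions: PPTS (cat.), MeOH, 0 °C to rt
Reagents that add atoms: none
Why: Mild acid-catalysed methanolysis cleaves the primary TES ether without base, so retro-aldol loss of formaldehyde from the β-hydroxy ketone should be avoided.

Step 10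
Reactants: 17 tert-butyl (2E,6E,11S)-11-(hydroxymethyl)-3,7,11-trimethyl-10-oxo-6-(prop-1-en-2-yl)trideca-2,6,12-trienoate; 18 dibutyl vinylboronate
Product: 20 tert-butyl (2E,6E)-10-[(5S)-2-hydroxy-5-methyl-5,6-dihydro-2H-1,2-oxaborinin-5-yl]-3,7-dimethyl-10-oxo-6-(prop-1-en-2-yl)deca-2,6-dienoate, via mixed butyl vinylboronate 19 (not isolated)
Conditions: 18, toluene, rt, BuOH removed under reduced pressure; second-generation Grubbs catalyst RuCl2(=CHPh)(H2IMes)(PCy3) (10 mol%), toluene, 60 °C; aqueous work-up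
Reagents that add atoms: water, O
Why: Ester exchange attaches the vinylboron unit to O19 and boron-tethered ring-closing metathesis with the C4 vinyl group should close the six-membered oxaborinine, in which C5=C6 is necessarily cis, while the hindered diene terminus and the more substituted alkenes stay out.

Step 11
Reactants: 20 tert-butyl (2E,6E)-10-[(5S)-2-hydroxy-5-methyl-5,6-dihydro-2H-1,2-oxaborinin-5-yl]-3,7-dimethyl-10-oxo-6-(prop-1-en-2-yl)deca-2,6-dienoate
Product: 21 tert-butyl (13E)-6β,19-[(hydroxyboranediyl)oxy]-3-oxolabda-8,13-dien-15-oate (4S,5R,6R,10S; trans-decalin with boron on C6β bonded to O19)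
Conditions: toluene (0.01 M), BHT, 160 °C, sealed tube
Reagents that add atoms: none
Why: A concerted, asynchronous thermal [4+2] cycloaddition in which the C7=C8–C9=C10 diene adds suprafacially to the boron-activated C5=C6 bond; the closest known reaction type is the intramolecular Diels–Alder reaction of alkenylboronic esters. Ring B is closed as the cyclohexene created by the cycloaddition itself, and ring A is closed by the same C5–C10 bond as a six-membered carbocycle through the C1–C4 tether in a chair-like transition state with the oxaborinine exo. C5 and C6 are controlled by the ring-locked cis dienophile (H5 and H6 syn, boron and C19 on one face) together with C4, because the tether leaves from ring carbon C4 and can bring the diene only to the oxaborinine face that carries C3. C10 is controlled by the diene geometry (C20 methyl inside, C1 outside) in the exo mode, which sets the C20 methyl anti to H5 and so gives the trans-decalin. The selectivity required is exo over endo, and it is secured by the C9 side chain, which collides with the tether in the cis-fused endo transition state, and by the lack of an endo-directing carbonyl on the dienophile. Regiochemistry is fixed by the tether, and the reversible 1,5-hydrogen shift from C20 to C7 that a cis-methyl diene can undergo on heating only regenerates the same diene geometry.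

Step 12
Reactants: 21 tert-butyl (13E)-6β,19-[(hydroxyboranediyl)oxy]-3-oxolabda-8,13-dien-15-oate
Product: 23 tert-butyl (13E)-3α,6β,19-trihydroxylabda-8,13-dien-15-oate, via 3α-hydroxy boronate 22 (not isolated)
Conditions: LiBH(s-Bu)3 (L-Selectride), THF, −78 °C; then NaOH, H2O2, 0 °C to rt
Reagents that add atoms: hydrogen peroxide, OO
Why: The bulky hydride should attack the 4,4-disubstituted C3 ketone along the equatorial trajectory to give the axial 3α-alcohol, and alkaline peroxide oxidises the C6–B bond with retention to the 6β-alcohol while freeing O19.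

Step 13
Reactants: 23 tert-butyl (13E)-3α,6β,19-trihydroxylabda-8,13-dien-15-oate
Product: 24 tert-butyl (13E)-3α,6β-dihydroxy-19-[(triethylsilyl)oxy]labda-8,13-dien-15-oate
Conditions: TESCl (1.05 equiv), imidazole, CH2Cl2, −40 °C
Reagents that add atoms: chlorotriethylsilane, CC[Si](Cl)(CC)CC
Why: The primary C19 hydroxyl should react far faster than the two hindered axial secondary hydroxyls.

Step 14
Reactants: 24 tert-butyl (13E)-3α,6β-dihydroxy-19-[(triethylsilyl)oxy]labda-8,13-dien-15-oate; 25 3-methylbutanoic anhydride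
Product: 26 tert-butyl (13E)-3α,6β-bis(3-methylbutanoyloxy)-19-[(triethylsilyl)oxy]labda-8,13-dien-15-oate
Conditions: 25 (6 equiv), DMAP (2 equiv), Et3N, toluene, 60 °C
Reagents that add atoms: none
Why: DMAP-catalysed acylation under forcing conditions should esterify both axial secondary alcohols, with configuration unchanged because the C–O bonds are not broken.

Step 15
Reactants: 26 tert-butyl (13E)-3α,6β-bis(3-methylbutanoyloxy)-19-[(triethylsilyl)oxy]labda-8,13-dien-15-oate
Product: 27 (13E)-19-hydroxy-3α,6β-bis(3-methylbutanoyloxy)labda-8,13-dien-15-oic acid (3R,4S,5R,6R,10S)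
Conditions: TFA, wet CH2Cl2 (1:4), 0 °C; neutral aqueous work-up
Reagents that add atoms: none
Why: Acidolysis removes the tert-butyl ester (as isobutene) and the primary TES ether in one operation, and the non-basic medium should suppress 6-O to 19-O acyl migration.

**Compound list**

1 | but-2-yn-1-ol | CC#CCO | starting material
2 | prop-1-en-2-ylmagnesium bromide | C=C(C)[Mg]Br | starting material
3 | allyl bromide | C=CCBr | starting material
4 | bromomagnesium (2Z)-3-(bromomagnesio)-2-(prop-1-en-2-yl)but-2-en-1-olate | C=C(C)/C(CO[Mg]Br)=C(\C)[Mg]Br | intermediate (not isolated)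
5 | (2Z)-3-methyl-2-(prop-1-en-2-yl)hexa-2,5-dien-1-ol | C=C(C)/C(CO)=C(\C)CC=C | intermediate
6 | (3Z)-3-(bromomethyl)-2,4-dimethylhepta-1,3,6-triene | C=C(C)/C(CBr)=C(\C)CC=C | intermediate
7 | tert-butyl 3-oxobutanoate | CC(=O)CC(=O)OC(C)(C)C | starting material
8 | sodium (2Z,6E)-1-tert-butoxy-7-methyl-1-oxo-6-(prop-1-en-2-yl)deca-2,6,9-trien-3-olate | C=C(C)/C(CC/C([O-])=C/C(=O)OC(C)(C)C)=C(\C)CC=C.[Na+] | intermediate (not isolated)
9 | tert-butyl (2Z,6E)-3-[(diethoxyphosphoryl)oxy]-7-methyl-6-(prop-1-en-2-yl)deca-2,6,9-trienoate | C=C(C)/C(CC/C(OP(=O)(OCC)OCC)=C/C(=O)OC(C)(C)C)=C(\C)CC=C | intermediate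
10 | tert-butyl (2E,6E)-3,7-dimethyl-6-(prop-1-en-2-yl)deca-2,6,9-trienoate | C=C(C)/C(CC/C(C)=C/C(=O)OC(C)(C)C)=C(\C)CC=C | intermediate
11 | tert-butyl (2E,6E)-10-(9-borabicyclo[3.3.1]nonan-9-yl)-3,7-dimethyl-6-(prop-1-en-2-yl)deca-2,6-dienoate | C=C(C)/C(CC/C(C)=C/C(=O)OC(C)(C)C)=C(\C)CCCB1C2CCCC1CCC2 | intermediate (not isolated)
12 | tert-butyl (2E,6E)-10-hydroxy-3,7-dimethyl-6-(prop-1-en-2-yl)deca-2,6-dienoate | C=C(C)/C(CC/C(C)=C/C(=O)OC(C)(C)C)=C(\C)CCCO | intermediate
13 | 2-methyl-2-vinyloxirane (racemic) | CC1(C=C)CO1 | starting material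
14 | tert-butyl (2E,6E,10S,11S)-10-hydroxy-11-(hydroxymethyl)-3,7,11-trimethyl-6-(prop-1-en-2-yl)trideca-2,6,12-trienoate | C=C(C)/C(CC/C(C)=C/C(=O)OC(C)(C)C)=C(\C)CC[C@H](O)[C@](C)(CO)C=C | intermediate
15 | tert-butyl (2E,6E,10S,11S)-10-hydroxy-3,7,11-trimethyl-6-(prop-1-en-2-yl)-11-{[(triethylsilyl)oxy]methyl}trideca-2,6,12-trienoate | C=C(C)/C(CC/C(C)=C/C(=O)OC(C)(C)C)=C(\C)CC[C@H](O)[C@](C)(CO[Si](CC)(CC)CC)C=C | intermediate
16 | tert-butyl (2E,6E,11S)-3,7,11-trimethyl-10-oxo-6-(prop-1-en-2-yl)-11-{[(triethylsilyl)oxy]methyl}trideca-2,6,12-trienoate | C=C(C)/C(CC/C(C)=C/C(=O)OC(C)(C)C)=C(\C)CCC(=O)[C@](C)(CO[Si](CC)(CC)CC)C=C | intermediate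
17 | tert-butyl (2E,6E,11S)-11-(hydroxymethyl)-3,7,11-trimethyl-10-oxo-6-(prop-1-en-2-yl)trideca-2,6,12-trienoate | C=C(C)/C(CC/C(C)=C/C(=O)OC(C)(C)C)=C(\C)CCC(=O)[C@](C)(CO)C=C | intermediate
18 | dibutyl vinylboronate | C=CB(OCCCC)OCCCC | starting material
19 | tert-butyl (2E,6E,11S)-11-({[butoxy(ethenyl)boranyl]oxy}methyl)-3,7,11-trimethyl-10-oxo-6-(prop-1-en-2-yl)trideca-2,6,12-trienoate | C=C(C)/C(CC/C(C)=C/C(=O)OC(C)(C)C)=C(\C)CCC(=O)[C@](C)(COB(OCCCC)C=C)C=C | intermediate (not isolated)
20 | tert-butyl (2E,6E)-10-[(5S)-2-hydroxy-5-methyl-5,6-dihydro-2H-1,2-oxaborinin-5-yl]-3,7-dimethyl-10-oxo-6-(prop-1-en-2-yl)deca-2,6-dienoate | C=C(C)/C(CC/C(C)=C/C(=O)OC(C)(C)C)=C(\C)CCC(=O)[C@]1(C)COB(O)C=C1 | intermediate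
21 | tert-butyl (13E)-6β,19-[(hydroxyboranediyl)oxy]-3-oxolabda-8,13-dien-15-oate (4S,5R,6R,10S) | CC1=C(CC/C(C)=C/C(=O)OC(C)(C)C)[C@@]2(C)CCC(=O)[C@](C)(COB3O)[C@@H]2[C@H]3C1 | intermediate
22 | tert-butyl (13E)-3α-hydroxy-6β,19-[(hydroxyboranediyl)oxy]labda-8,13-dien-15-oate | CC1=C(CC/C(C)=C/C(=O)OC(C)(C)C)[C@@]2(C)CC[C@@H](O)[C@](C)(COB3O)[C@@H]2[C@H]3C1 | intermediate (not isolated)
23 | tert-butyl (13E)-3α,6β,19-trihydroxylabda-8,13-dien-15-oate (3R,4S,5R,6R,10S) | CC1=C(CC/C(C)=C/C(=O)OC(C)(C)C)[C@@]2(C)CC[C@@H](O)[C@](C)(CO)[C@@H]2[C@H](O)C1 | intermediate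
24 | tert-butyl (13E)-3α,6β-dihydroxy-19-[(triethylsilyl)oxy]labda-8,13-dien-15-oate | CC1=C(CC/C(C)=C/C(=O)OC(C)(C)C)[C@@]2(C)CC[C@@H](O)[C@](C)(CO[Si](CC)(CC)CC)[C@@H]2[C@H](O)C1 | intermediate
25 | 3-methylbutanoic anhydride | CC(C)CC(=O)OC(=O)CC(C)C | starting material
26 | tert-butyl (13E)-3α,6β-bis(3-methylbutanoyloxy)-19-[(triethylsilyl)oxy]labda-8,13-dien-15-oate | CC1=C(CC/C(C)=C/C(=O)OC(C)(C)C)[C@@]2(C)CC[C@@H](OC(=O)CC(C)C)[C@](C)(CO[Si](CC)(CC)CC)[C@@H]2[C@H](OC(=O)CC(C)C)C1 | intermediate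
27 | (13E)-19-hydroxy-3α,6β-bis(3-methylbutanoyloxy)labda-8,13-dien-15-oic acid (3R,4S,5R,6R,10S) | CC1=C(CC/C(C)=C/C(=O)O)[C@@]2(C)CC[C@@H](OC(=O)CC(C)C)[C@](C)(CO)[C@@H]2[C@H](OC(=O)CC(C)C)C1 | target

**Step count.** Total: 15 steps. Longest linear sequence: 15 steps (from 1; compounds 2, 3, 7, 13, 18 and 25 are purchased).

**Steps most likely to fail**

Step 11. The cycloaddition may be too slow at the fully substituted diene terminus with a dienophile that is only weakly activated, so that protodeboronation, ester thermolysis or hydrogen shifts outrun ring formation, and the exo preference may erode. The fallback keeps the O19 tether but uses a strongly activated sulfonyl dienophile. It sets out from 17: 2-chloroethanesulfonyl chloride and Et3N should give the vinylsulfonate F1, and ring-closing metathesis the α,β-unsaturated δ-sultone F2. Its intramolecular Diels–Alder reaction (toluene, 110–130 °C) should give the sultone adduct F3, and LiBH(s-Bu)3 the 3α-alcohol F4. Metalation next to sulfur (LDA) and oxidation with bis(trimethylsilyl) peroxide should excise sulfur and give the 6-ketone diol F5. NaBH4, attacking from the α face opposite C19 and C20, should then return the route at triol 23.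

Step 10. Boronate exchange may stay incomplete, the mixed boronate may hydrolyse, and the ruthenium carbene may be slowed at the neopentylic vinyl group by the free β-hydroxy ketone and boronic acid. The fallback replaces boron by a robust silicon tether and needs no TES shuffle. It sets out from 14: chlorodimethylvinylsilane and imidazole should silylate only the primary hydroxyl to give the vinylsilyl ether F6, and ring-closing metathesis the cyclic alkenylsiloxane F7. Dess–Martin oxidation should give the ketone F8, and a thermal intramolecular Diels–Alder reaction at higher temperature the siloxane-bridged adduct F9. LiBH(s-Bu)3 should give the 3α-alcohol F10, which without isolation is submitted to Tamao oxidation (H2O2, KF, KHCO3), returning the route at triol 23.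

Step 6. The iridium hydride may add to the conjugated diene or the enoate instead of being recycled, which would lower turnover and enantioselectivity. The fallback avoids metal hydrides and sets out from 12: Dess–Martin oxidation should give the aldehyde F11. The allyl donor is made separately from 13: Ni(cod)2/PCy3-catalysed SN2′ borylative opening with bis(pinacolato)diboron should give the (E)-hydroxy allylboronate F12, and TESCl its silyl ether F13. Allylboration of F11 with F13, catalysed by the appropriate enantiomer of the chiral phosphoric acid TRIP, should proceed through a closed chair transition state and deliver the mono-TES ether 15 directly, where the route is rejoined (step 7 is then not needed).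

**Further compounds**

F1 | step 11 | tert-butyl (2E,6E,11S)-11-{[(ethenylsulfonyl)oxy]methyl}-3,7,11-trimethyl-10-oxo-6-(prop-1-en-2-yl)trideca-2,6,12-trienoate | C=C(C)/C(CC/C(C)=C/C(=O)OC(C)(C)C)=C(\C)CCC(=O)[C@](C)(COS(=O)(=O)C=C)C=C
F2 | step 11 | tert-butyl (2E,6E)-3,7-dimethyl-10-[(5S)-5-methyl-2,2-dioxo-5,6-dihydro-1,2-oxathiin-5-yl]-10-oxo-6-(prop-1-en-2-yl)deca-2,6-dienoate | C=C(C)/C(CC/C(C)=C/C(=O)OC(C)(C)C)=C(\C)CCC(=O)[C@]1(C)COS(=O)(=O)C=C1
F3 | step 11 | tert-butyl (13E)-3-oxo-6β,19-(sulfonyloxy)labda-8,13-dien-15-oate (sultone adduct) | CC1=C(CC/C(C)=C/C(=O)OC(C)(C)C)[C@@]2(C)CCC(=O)[C@](C)(COS3(=O)=O)[C@@H]2[C@H]3C1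
F4 | step 11 | tert-butyl (13E)-3α-hydroxy-6β,19-(sulfonyloxy)labda-8,13-dien-15-oate | CC1=C(CC/C(C)=C/C(=O)OC(C)(C)C)[C@@]2(C)CC[C@@H](O)[C@](C)(COS3(=O)=O)[C@@H]2[C@H]3C1
F5 | step 11 | tert-butyl (13E)-3α,19-dihydroxy-6-oxolabda-8,13-dien-15-oate | CC1=C(CC/C(C)=C/C(=O)OC(C)(C)C)[C@@]2(C)CC[C@@H](O)[C@](C)(CO)[C@@H]2C(=O)C1
F6 | step 10 | tert-butyl (2E,6E,10S,11S)-11-({[ethenyl(dimethyl)silyl]oxy}methyl)-10-hydroxy-3,7,11-trimethyl-6-(prop-1-en-2-yl)trideca-2,6,12-trienoate | C=C(C)/C(CC/C(C)=C/C(=O)OC(C)(C)C)=C(\C)CC[C@H](O)[C@](C)(CO[Si](C)(C)C=C)C=C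
F7 | step 10 | tert-butyl (2E,6E,10S)-10-hydroxy-3,7-dimethyl-6-(prop-1-en-2-yl)-10-[(5S)-2,2,5-trimethyl-5,6-dihydro-2H-1,2-oxasilin-5-yl]deca-2,6-dienoate | C=C(C)/C(CC/C(C)=C/C(=O)OC(C)(C)C)=C(\C)CC[C@H](O)[C@]1(C)CO[Si](C)(C)C=C1
F8 | step 10 | tert-butyl (2E,6E)-3,7-dimethyl-10-oxo-6-(prop-1-en-2-yl)-10-[(5S)-2,2,5-trimethyl-5,6-dihydro-2H-1,2-oxasilin-5-yl]deca-2,6-dienoate | C=C(C)/C(CC/C(C)=C/C(=O)OC(C)(C)C)=C(\C)CCC(=O)[C@]1(C)CO[Si](C)(C)C=C1
F9 | step 10 | tert-butyl (13E)-6β,19-[(dimethylsilanediyl)oxy]-3-oxolabda-8,13-dien-15-oate | CC1=C(CC/C(C)=C/C(=O)OC(C)(C)C)[C@@]2(C)CCC(=O)[C@](C)(CO[Si]3(C)C)[C@@H]2[C@H]3C1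
F10 | step 10 | tert-butyl (13E)-6β,19-[(dimethylsilanediyl)oxy]-3α-hydroxylabda-8,13-dien-15-oate | CC1=C(CC/C(C)=C/C(=O)OC(C)(C)C)[C@@]2(C)CC[C@@H](O)[C@](C)(CO[Si]3(C)C)[C@@H]2[C@H]3C1
F11 | step 6 | tert-butyl (2E,6E)-3,7-dimethyl-10-oxo-6-(prop-1-en-2-yl)deca-2,6-dienoate | C=C(C)/C(CC/C(C)=C/C(=O)OC(C)(C)C)=C(\C)CCC=O
F12 | step 6 | (2E)-2-methyl-4-(4,4,5,5-tetramethyl-1,3,2-dioxaborolan-2-yl)but-2-en-1-ol | OC/C(C)=C/CB1OC(C)(C)C(C)(C)O1
F13 | step 6 | triethyl{[(2E)-2-methyl-4-(4,4,5,5-tetramethyl-1,3,2-dioxaborolan-2-yl)but-2-en-1-yl]oxy}silane | CC[Si](CC)(CC)OC/C(C)=C/CB1OC(C)(C)C(C)(C)O1
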